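Labels: ring C1 (carbinol), C2, C3, C4 (Br, CH3), C5 (Cl), C6; chain C7 (=CH2), C8, C9, C10 (carbinol), C11 (isopropenyl). Everything rests on C10, which sits between primary C9 and sp2 C11 and, as a ketone, is simply carbon monoxide. One palladium-catalysed carbonylative coupling joins a B-alkyl-9-BBN, CO and 2-bromopropene. It forges C9–C10 and C10–C11 together while the cyclohexane ring C1–C6 with its three stereocentres looks on. The borane comes from a 2-substituted butadiene that already holds the finished ring: C1 triethylsilyl ether, C4–Br, C5–Cl. Catalyst-controlled reduction then sets C10.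

Key step: step 11

Assumption: the facial sense of the amine catalyst of step 3 with isoprene is inferred by analogy, so the catalyst antipode (L,L or D,D series) that delivers (S)-7 is the one used; the aryl ester offers recrystallisation as a means of enantiomeric enrichment.

Relative configuration aimed at: C1–O and C4–Br on the same ring face, C5–Cl on the opposite face (Br/Cl trans).

Step 1
Reactants: 1 2,2-dimethyl-1,3-dioxan-5-one; 2 4-methoxybenzoyl chloride
Product: 4 2,2-dimethyl-4H-1,3-dioxin-5-yl 4-methoxybenzoate, via potassium enolate 3 (not isolated)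
Conditions: KN(SiMe3)2, THF, −78 °C; then 2, −78 → 0 °C
Reagents that add atoms: none
Why: The hard acyl chloride captures the potassium enolate on oxygen (enolate O-acylation), and the silazide base avoids the hydride-transfer reduction that amide bases with β-hydrogens inflict on this ketone.

Step 2
Reactants: 4 2,2-dimethyl-4H-1,3-dioxin-5-yl 4-methoxybenzoate
Product: 5 2-(4-methoxybenzoyloxy)acrolein
Conditions: toluene, reflux, BHT (trace), acetone distilled off
Reagents that add atoms: none
Why: Thermal retro-hetero-Diels–Alder cleavage of the 4H-1,3-dioxin expels acetone, whose removal drives the cycloreversion to the 2-acyloxyacrolein.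

Step 3
Reactants: 5 2-(4-methoxybenzoyloxy)acrolein; 6 isoprene
Product: 7 (1S)-1-formyl-4-methylcyclohex-3-en-1-yl 4-methoxybenzoate
Conditions: chiral triamine from reduction of H-Phe-Leu-pyrrolidide (10 mol %), C6F5SO3H (2.75 equiv per triamine), EtNO2, 0 °C → rt
Reagents that add atoms: none
Why: This is an enantioselective Diels–Alder reaction under iminium catalysis by a chiral primary ammonium salt, a catalyst class made for α-acyloxyacroleins, in which the larger HOMO coefficient at C1 of isoprene bonds to the β-carbon of the dienophile (para adduct, CH3 on C4) and the shielded face of the iminium ion sets C1 as S.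

Step 4
Reactants: 7 (1S)-1-formyl-4-methylcyclohex-3-en-1-yl 4-methoxybenzoate
Product: 9 (1S)-1-ethynyl-4-methylcyclohex-3-en-1-ol, via propargylic ester 8 (not isolated)
Conditions: dimethyl (1-diazo-2-oxopropyl)phosphonate, K2CO3, MeOH, 0 °C → rt; then NaOMe (cat.), 40 °C, same flask
Reagents that add atoms: dimethyl (1-diazo-2-oxopropyl)phosphonate, COP(=O)(OC)C(=[N+]=[N-])C(C)=O
Why: Ohira–Bestmann homologation (diazomethylphosphonate freed in situ, alkylidene carbene, 1,2-H shift) turns the non-enolisable aldehyde into the terminal alkyne without touching C1, and methoxide then transesterifies the tertiary aryl ester in the same flask.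

Step 5
Reactants: 9 (1S)-1-ethynyl-4-methylcyclohex-3-en-1-ol
Product: 10 (1S,3S,6R)-3-ethynyl-6-methyl-7-oxabicyclo[4.1.0]heptan-3-ol (epoxide cis to OH)
Conditions: VO(acac)2 (3 mol %), t-BuOOH (decane solution), CH2Cl2, 0 °C → rt
Reagents that add atoms: tert-butyl hydroperoxide, CC(C)(C)OO
Why: In this hydroxyl-directed epoxidation of a cyclohex-3-enol, as known for terpinen-4-ol, the vanadium alkoxide of the axial C1–OH delivers oxygen to the ring face it occupies, which sets C4 (R) and C5 (S) cis to the hydroxyl while the alkyne stays inert.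

Step 6
Reactants: 10 (1S,3S,6R)-3-ethynyl-6-methyl-7-oxabicyclo[4.1.0]heptan-3-ol
Product: 11 triethyl{[(1S,3S,6R)-3-ethynyl-6-methyl-7-oxabicyclo[4.1.0]heptan-3-yl]oxy}silane
Conditions: Et3SiCl, imidazole, DMAP (cat.), DMF, rt → 40 °C
Reagents that add atoms: chlorotriethylsilane, CC[Si](Cl)(CC)CC
Why: Chlorosilane/imidazole silylation is chosen over the silyl triflate, which isomerises trisubstituted epoxides, and the triethylsilyl group is sturdy enough for steps 7–12, leaves C4–OH as the only free hydroxyl in step 8 and screens the C7 methylene in step 10.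

Step 7
Reactants: 11 triethyl{[(1S,3S,6R)-3-ethynyl-6-methyl-7-oxabicyclo[4.1.0]heptan-3-yl]oxy}silane
Product: 12 (1R,2R,4S)-2-chloro-4-ethynyl-1-methyl-4-(triethylsilyloxy)cyclohexan-1-ol
Conditions: LiCl (5 equiv), AcOH (3 equiv), THF, rt
Reagents that add atoms: lithium chloride, [Li+].[Cl-]
Why: Halohydrin formation with LiCl/AcOH is an SN2-type epoxide opening in which chloride enters anti at the less substituted C5 (inversion) in the trans-diaxial Fürst–Plattner mode, through the half-chair with equatorial silyloxy and axial ethynyl groups, while the C4–O bond and its configuration are kept.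

Step 8
Reactants: 12 (1R,2R,4S)-2-chloro-4-ethynyl-1-methyl-4-(triethylsilyloxy)cyclohexan-1-ol
Product: 13 triethyl{[(1S,3R,4R)-4-bromo-3-chloro-1-ethynyl-4-methylcyclohexyl]oxy}silane
Conditions: 1-bromo-N,N,2-trimethylprop-1-en-1-amine (1.5 equiv), CH2Cl2, 0 °C → rt
Reagents that add atoms: 1-bromo-N,N,2-trimethylprop-1-en-1-amine, CC(C)=C(Br)N(C)C
Why: Deoxybromination with an α-bromoenamine works on tertiary alcohols under neutral conditions and activates only the free C4–OH, and the antiperiplanar C5 chlorine (diaxial conformer, tolerable because the ethynyl group is slim) assists ionisation by classical neighbouring-group participation, so bromide enters tertiary C4 from the face the oxygen left and the trans C4–Br/C5–Cl pair results with retention.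

Step 9
Reactants: 13 triethyl{[(1S,3R,4R)-4-bromo-3-chloro-1-ethynyl-4-methylcyclohexyl]oxy}silane; 14 ethylene
Product: 15 {[(1S,3R,4R)-4-bromo-1-(buta-1,3-dien-2-yl)-3-chloro-4-methylcyclohexyl]oxy}triethylsilane
Conditions: second-generation Grubbs catalyst RuCl2(=CHPh)(PCy3)(SIMes) (5 mol %), ethylene (1–2 bar), CH2Cl2, rt → 40 °C
Reagents that add atoms: none
Why: In this ethylene–alkyne cross (enyne) metathesis the ruthenium methylidene adds to the terminal alkyne and ethylene releases the resulting vinylcarbene as the 2-substituted butadiene, with silyl ether and alkyl halides as spectators and no stereocentre involved.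

Step 10
Reactants: 15 {[(1S,3R,4R)-4-bromo-1-(buta-1,3-dien-2-yl)-3-chloro-4-methylcyclohexyl]oxy}triethylsilane; 16 9-borabicyclo[3.3.1]nonane
Product: 17 9-{3-[(1S,3R,4R)-4-bromo-3-chloro-4-methyl-1-(triethylsilyloxy)cyclohexyl]but-3-en-1-yl}-9-borabicyclo[3.3.1]nonane
Conditions: 9-BBN (1.1 equiv B–H), THF, 0 °C → rt; solution carried on as such
Reagents that add atoms: none
Why: Anti-Markovnikov hydroboration with a bulky dialkylborane picks the monosubstituted C8=C9 vinyl group (boron on C9), as known for 2-substituted butadienes such as myrcene, because hydrogen delivery to C7 would have to occur next to quaternary C1 and its triethylsilyloxy group.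

Step 11
Reactants: 17 9-{3-[(1S,3R,4R)-4-bromo-3-chloro-4-methyl-1-(triethylsilyloxy)cyclohexyl]but-3-en-1-yl}-9-borabicyclo[3.3.1]nonane; 18 carbon monoxide; 19 2-bromopropene
Product: 20 6-[(1S,3R,4R)-4-bromo-3-chloro-4-methyl-1-(triethylsilyloxy)cyclohexyl]-2-methylhepta-1,6-dien-3-one
Conditions: Pd(PPh3)4 (5 mol %), K3PO4 (3 equiv), CO (1–3 bar), 19 (3 equiv), BHT (trace), THF–toluene, 20–25 °C, dark
Reagents that add atoms: none
Why: Zerovalent palladium inserts into the C(sp2)–Br bond of 19, CO migrates into the alkenyl–palladium bond to give a methacryloyl complex of divalent palladium, the phosphate-activated borate hands over its primary C9 alkyl group, and reductive elimination releases 20, so that C10–C11 and C9–C10 are made in this order in one flask. The closest known reaction type is the carbonylative Suzuki–Miyaura coupling of 9-alkyl-9-BBN derivatives with haloalkenes to α,β-unsaturated ketones. No ring is closed and no stereocentre is created, and C1, C4 and C5 are spectators. Carbonylative coupling must beat direct coupling, which is secured because CO insertion into the alkenyl complex at room temperature is much faster than the slow transmetalation of a B-alkyl group, and because the acyl(alkyl)palladium species eliminates reductively before β-hydride loss from C8. Selectivity for the alkenyl bromide over C4–Br and C5–Cl follows from these hindered tertiary and secondary sp3 sites being closed to SN2-type oxidative addition, with darkness and BHT shutting down radical activation and the excess of volatile 19 offsetting the retarding effect of CO on oxidative addition. The substrate helps through its silyl ether at C1 (an allylic ester would ionise to a π-allyl complex) and through the 9-BBN cage, whose secondary B–C bonds migrate far more slowly than the primary C9–B bond.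

Step 12
Reactants: 20 6-[(1S,3R,4R)-4-bromo-3-chloro-4-methyl-1-(triethylsilyloxy)cyclohexyl]-2-methylhepta-1,6-dien-3-one
Product: 21 (3R)-6-[(1S,3R,4R)-4-bromo-3-chloro-4-methyl-1-(triethylsilyloxy)cyclohexyl]-2-methylhepta-1,6-dien-3-ol
Conditions: (S)-2-methyl-CBS-oxazaborolidine (20 mol %), catecholborane (1.8 equiv), toluene, −78 °C; MeOH quench
Reagents that add atoms: none
Why: In the Corey–Bakshi–Shibata reduction the enone binds to the (S)-oxazaborolidine with the branched isopropenyl group as the large and the C9 methylene as the small substituent, so hydride reaches the face that gives (R)-C10 (the sense of acetophenone to (R)-1-phenylethanol), and catecholborane at −78 °C leaves both 1,1-disubstituted alkenes alone.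

Step 13
Reactants: 21 (3R)-6-[(1S,3R,4R)-4-bromo-3-chloro-4-methyl-1-(triethylsilyloxy)cyclohexyl]-2-methylhepta-1,6-dien-3-ol
Product: 22 (1S,3R,4R)-4-bromo-3-chloro-1-[(5R)-5-hydroxy-6-methylhepta-1,6-dien-2-yl]-4-methylcyclohexan-1-ol (target)
Conditions: HF·pyridine, pyridine, THF, 0 °C → rt
Reagents that add atoms: none
Why: Fluoride-induced Si–O cleavage with pyridine-buffered HF is neither basic enough for E2 loss of the tertiary bromide nor acidic enough to ionise the two allylic alcohols.

Compound list
1 | 2,2-dimethyl-1,3-dioxan-5-one | CC1(C)OCC(=O)CO1 | starting material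
2 | 4-methoxybenzoyl chloride | COc1ccc(cc1)C(Cl)=O | starting material
3 | potassium 2,2-dimethyl-4H-1,3-dioxin-5-olate | CC1(C)OCC([O-])=CO1.[K+] | intermediate
4 | 2,2-dimethyl-4H-1,3-dioxin-5-yl 4-methoxybenzoate | COc1ccc(cc1)C(=O)OC1=COC(C)(C)OC1 | intermediate
5 | 2-(4-methoxybenzoyloxy)acrolein | C=C(C=O)OC(=O)c1ccc(OC)cc1 | intermediate
6 | isoprene | C=CC(C)=C | starting material
7 | (1S)-1-formyl-4-methylcyclohex-3-en-1-yl 4-methoxybenzoate | O=C[C@]1(OC(=O)c2ccc(OC)cc2)CCC(C)=CC1 | intermediate
8 | (1S)-1-ethynyl-4-methylcyclohex-3-en-1-yl 4-methoxybenzoate | C#C[C@]1(OC(=O)c2ccc(OC)cc2)CCC(C)=CC1 | intermediate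
9 | (1S)-1-ethynyl-4-methylcyclohex-3-en-1-ol | C#C[C@]1(O)CCC(C)=CC1 | intermediate
10 | (1S,3S,6R)-3-ethynyl-6-methyl-7-oxabicyclo[4.1.0]heptan-3-ol | C#C[C@]1(O)CC[C@@]2(C)O[C@H]2C1 | intermediate
11 | triethyl{[(1S,3S,6R)-3-ethynyl-6-methyl-7-oxabicyclo[4.1.0]heptan-3-yl]oxy}silane | C#C[C@]1(O[Si](CC)(CC)CC)CC[C@@]2(C)O[C@H]2C1 | intermediate
12 | (1R,2R,4S)-2-chloro-4-ethynyl-1-methyl-4-(triethylsilyloxy)cyclohexan-1-ol | C#C[C@]1(O[Si](CC)(CC)CC)CC[C@@](C)(O)[C@H](Cl)C1 | intermediate
13 | triethyl{[(1S,3R,4R)-4-bromo-3-chloro-1-ethynyl-4-methylcyclohexyl]oxy}silane | C#C[C@]1(O[Si](CC)(CC)CC)CC[C@@](C)(Br)[C@H](Cl)C1 | intermediate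
14 | ethylene | C=C | starting material
15 | {[(1S,3R,4R)-4-bromo-1-(buta-1,3-dien-2-yl)-3-chloro-4-methylcyclohexyl]oxy}triethylsilane | C=CC(=C)[C@]1(O[Si](CC)(CC)CC)CC[C@@](C)(Br)[C@H](Cl)C1 | intermediate
16 | 9-borabicyclo[3.3.1]nonane | B1C2CCCC1CCC2 | starting material
17 | 9-{3-[(1S,3R,4R)-4-bromo-3-chloro-4-methyl-1-(triethylsilyloxy)cyclohexyl]but-3-en-1-yl}-9-borabicyclo[3.3.1]nonane | C(CC(=C)[C@]1(O[Si](CC)(CC)CC)CC[C@@](C)(Br)[C@H](Cl)C1)B1C2CCCC1CCC2 | intermediate
18 | carbon monoxide | [C-]#[O+] | starting material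
19 | 2-bromopropene | C=C(C)Br | starting material
20 | 6-[(1S,3R,4R)-4-bromo-3-chloro-4-methyl-1-(triethylsilyloxy)cyclohexyl]-2-methylhepta-1,6-dien-3-one | C=C(C)C(=O)CCC(=C)[C@]1(O[Si](CC)(CC)CC)CC[C@@](C)(Br)[C@H](Cl)C1 | intermediate
21 | (3R)-6-[(1S,3R,4R)-4-bromo-3-chloro-4-methyl-1-(triethylsilyloxy)cyclohexyl]-2-methylhepta-1,6-dien-3-ol | C=C(C)[C@H](O)CCC(=C)[C@]1(O[Si](CC)(CC)CC)CC[C@@](C)(Br)[C@H](Cl)C1 | intermediate
22 | (1S,3R,4R)-4-bromo-3-chloro-1-[(5R)-5-hydroxy-6-methylhepta-1,6-dien-2-yl]-4-methylcyclohexan-1-ol | C=C(C)[C@H](O)CCC(=C)[C@]1(O)CC[C@@](C)(Br)[C@H](Cl)C1 | target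

Total step count: 13
Longest linear sequence: 13 steps (1 → 22)

Steps most likely to fail

Step 11. Oxidative addition of the alkenyl bromide may stall under CO. CO-free coupling may also intrude, or the isopropenyl ketone may be consumed by oligomerisation or conjugate addition while it forms. The fallback sets out from 17 and comes back at 20; it builds the two bonds one after the other without palladium.
- Hydride-promoted carbonylation of the borane (CO 1 bar, KBH(OiPr)3, THF, 0 °C, then H2O2 in pH 7 buffer) should give 4-[(1S,3R,4R)-4-bromo-3-chloro-4-methyl-1-(triethylsilyloxy)cyclohexyl]pent-4-enal F1.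
- Commercial CH2=C(CH3)MgBr in THF at −78 °C adds to it and gives 6-[(1S,3R,4R)-4-bromo-3-chloro-4-methyl-1-(triethylsilyloxy)cyclohexyl]-2-methylhepta-1,6-dien-3-ol as both C10 epimers F2.
- Dess–Martin periodinane with NaHCO3 in CH2Cl2 then oxidises the mixture to 20.

Step 8. Proton loss to alkenes may outrun bromide capture, or weak chlorine bridging may erode the facial selectivity at C4. The fallback sets out from 10 and comes back at 13. It swaps the neutral activation for acidic, reversible conditions, under which alkenes are returned to the tertiary bromide by Markovnikov HBr addition, and it guards C1 as an ester that ionises far less readily than the C4 alcohol.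
- Ac2O, Et3N and DMAP give (1S,3S,6R)-3-ethynyl-6-methyl-7-oxabicyclo[4.1.0]heptan-3-yl acetate F3.
- LiCl/AcOH in THF gives (1S,3R,4R)-3-chloro-1-ethynyl-4-hydroxy-4-methylcyclohexyl acetate F4.
- Me3SiBr in CH2Cl2 at 0 °C gives (1S,3R,4R)-4-bromo-3-chloro-1-ethynyl-4-methylcyclohexyl acetate F5.
- i-Bu2AlH in CH2Cl2 at −78 °C frees (1S,3R,4R)-4-bromo-3-chloro-1-ethynyl-4-methylcyclohexan-1-ol F6.
- Et3SiOTf with 2,6-lutidine (no epoxide is left at this stage) gives 13.

Step 3. Facial discrimination with an acyclic diene may be insufficient, and the acidic salt may polymerise isoprene or the dienophile. The fallback sets out from 6 and comes back at 9; it sets C1 by reagent-controlled epoxidation instead of cycloaddition.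
- AlCl3-promoted Diels–Alder reaction of 6 with methyl propiolate gives methyl 4-methylcyclohexa-1,4-diene-1-carboxylate F7.
- i-Bu2AlH gives (4-methylcyclohexa-1,4-dien-1-yl)methanol F8.
- Sharpless asymmetric epoxidation (Ti(OiPr)4, L-(+)-diethyl tartrate, t-BuOOH, 4 Å sieves, CH2Cl2, −20 °C) of the allylic alkene gives [(1S,6S)-4-methyl-7-oxabicyclo[4.1.0]hept-3-en-1-yl]methanol F9.
- LiAlH4 opens the oxirane at its secondary carbon to give (1S)-1-(hydroxymethyl)-4-methylcyclohex-3-en-1-ol F10.
- Parikh–Doering oxidation gives (1S)-1-hydroxy-4-methylcyclohex-3-ene-1-carbaldehyde F11.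
- Ohira–Bestmann homologation gives 9.

Further compounds
F1 | step 11 | 4-[(1S,3R,4R)-4-bromo-3-chloro-4-methyl-1-(triethylsilyloxy)cyclohexyl]pent-4-enal | O=CCCC(=C)[C@]1(O[Si](CC)(CC)CC)CC[C@@](C)(Br)[C@H](Cl)C1
F2 | step 11 | 6-[(1S,3R,4R)-4-bromo-3-chloro-4-methyl-1-(triethylsilyloxy)cyclohexyl]-2-methylhepta-1,6-dien-3-ol, both C10 epimers | C=C(C)C(O)CCC(=C)[C@]1(O[Si](CC)(CC)CC)CC[C@@](C)(Br)[C@H](Cl)C1
F3 | step 8 | (1S,3S,6R)-3-ethynyl-6-methyl-7-oxabicyclo[4.1.0]heptan-3-yl acetate | C#C[C@]1(OC(C)=O)CC[C@@]2(C)O[C@H]2C1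
F4 | step 8 | (1S,3R,4R)-3-chloro-1-ethynyl-4-hydroxy-4-methylcyclohexyl acetate | C#C[C@]1(OC(C)=O)CC[C@@](C)(O)[C@H](Cl)C1
F5 | step 8 | (1S,3R,4R)-4-bromo-3-chloro-1-ethynyl-4-methylcyclohexyl acetate | C#C[C@]1(OC(C)=O)CC[C@@](C)(Br)[C@H](Cl)C1
F6 | step 8 | (1S,3R,4R)-4-bromo-3-chloro-1-ethynyl-4-methylcyclohexan-1-ol | C#C[C@]1(O)CC[C@@](C)(Br)[C@H](Cl)C1
F7 | step 3 | methyl 4-methylcyclohexa-1,4-diene-1-carboxylate | COC(=O)C1=CCC(C)=CC1
F8 | step 3 | (4-methylcyclohexa-1,4-dien-1-yl)methanol | OCC1=CCC(C)=CC1
F9 | step 3 | [(1S,6S)-4-methyl-7-oxabicyclo[4.1.0]hept-3-en-1-yl]methanol | OC[C@@]12CC=C(C)C[C@@H]1O2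
F10 | step 3 | (1S)-1-(hydroxymethyl)-4-methylcyclohex-3-en-1-ol | OC[C@]1(O)CCC(C)=CC1
F11 | step 3 | (1S)-1-hydroxy-4-methylcyclohex-3-ene-1-carbaldehyde | O=C[C@]1(O)CCC(C)=CC1
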